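Target ring numbering used in all comments: O1, C2 (3,4,5-trimethoxyphenyl), C3 (CH2OH), C4 (2,4,5-trimethoxybenzyl), C5 (OCH2).

- Retrosynthesis: C3–CH2OH is traced back to C3–CH2SiMe2Ph (C–Si to C–O kept for the last step), C5H2 to a lactone C=O, and the C3–H/C4–H pair to a C3=C4 double bond.
- Enabling feature: in ring O1–C2–C3–C4–C5 the neighbours C3 and C4 each carry a one-carbon branch and sit beside the benzylic C2–O1 unit. With C3=C4 and C5 as carbonyl this is a fully substituted butenolide whose O1–C2–C3≡C4 part is a propargylic alcohol, so C3–CH2Si, C4–C5 and O1–C5 are cut together.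
- The alkynol is then cut at C2–C3 (aryl aldehyde plus terminal alkyne) and at ArCH2–C(sp) (aryl Grignard reagent plus silyl-capped propargyl bromide).
- Forward: the chain ArCH2–C≡C–CH(OH)Ar is joined in steps 1–3, the single ring closes in step 5, and steps 6–9 adjust oxidation levels (C=C, lactone to ether, Si to OH).
- Stereochemistry: C2 comes from a BINOL–titanium alkynylzinc addition (step 3); C3 and C4 arise together in step 6 by syn hydrogenation on the face away from the C2 aryl group, giving the all-cis (2R,3R,4R) array.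

Key step: step 5

Assumption: the facial sense of step 3 is taken to match BINOL–titanium alkylzinc additions ((R)-ligand, Re face); the configuration of 8 would be confirmed through its MTPA esters before it is carried on, the (S)-ligand being the remedy if the sense is reversed.

Step 1
Reactants: 1 1-bromo-2,4,5-trimethoxybenzene; 2 3-bromo-1-(trimethylsilyl)prop-1-yne
Product: 4 trimethyl[3-(2,4,5-trimethoxyphenyl)prop-1-yn-1-yl]silane, via (2,4,5-trimethoxyphenyl)magnesium bromide 3 (not isolated)
Conditions: Mg, LiCl, THF, 23 °C; then 2, CuBr·SMe2 (5 mol%), 0 → 23 °C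
Reagents that add atoms: none
Why: Copper-catalysed coupling of an aryl Grignard reagent with a propargylic bromide (SN2 substitution at CH2); the trimethylsilyl cap shields the alkyne terminus against SN2′ attack, which would give an allene, and removes the acidic acetylenic hydrogen.

Step 2
Reactants: 4 trimethyl[3-(2,4,5-trimethoxyphenyl)prop-1-yn-1-yl]silane
Product: 5 1,2,4-trimethoxy-5-(prop-2-yn-1-yl)benzene
Conditions: K2CO3 (0.2 equiv), MeOH/THF, 0 °C
Reagents that add atoms: none
Why: Carbonate-catalysed methanolysis of the alkynyl C–Si bond (protodesilylation), run cold and stopped early so that the doubly activated ArCH2 group does not isomerise to the allene.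

Step 3
Reactants: 5 1,2,4-trimethoxy-5-(prop-2-yn-1-yl)benzene (2 equiv, excess recovered); 6 3,4,5-trimethoxybenzaldehyde
Product: 8 (S)-1-(3,4,5-trimethoxyphenyl)-4-(2,4,5-trimethoxyphenyl)but-2-yn-1-ol, via alkynyl(ethyl)zinc 7 (not isolated)
Conditions: Et2Zn (2 equiv), dicyclohexylamine (5 mol%), Et2O, 23 °C; then (R)-1,1′-bi-2-naphthol (20 mol%), Ti(OiPr)4 (50 mol%); then 6, 23 °C; aq. NH4Cl
Reagents that add atoms: none
Why: Catalytic enantioselective alkynylzinc addition to an aromatic aldehyde under BINOL–titanium control; the (R)-ligand should direct the alkynyl group to the Re face of the carbonyl, which sets the carbinol as (S) in 8 (the spatial arrangement of C2 in the target), and no base-labile ynone is ever made.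

Step 4
Reactants: 9 (chloromethyl)dimethyl(phenyl)silane
Product: 10 [(dimethylphenylsilyl)methyl]magnesium chloride (titrated Et2O solution, used directly)
Conditions: Mg, Et2O, reflux
Reagents that add atoms: magnesium, [Mg]
Why: Magnesium insertion into the C–Cl bond (Grignard formation), routine for α-silylmethyl chlorides.

Step 5
Reactants: 8 (S)-1-(3,4,5-trimethoxyphenyl)-4-(2,4,5-trimethoxyphenyl)but-2-yn-1-ol; 10 [(dimethylphenylsilyl)methyl]magnesium chloride (3.5 equiv)
Product: 13 (S)-4-[(dimethylphenylsilyl)methyl]-3-(2,4,5-trimethoxybenzyl)-5-(3,4,5-trimethoxyphenyl)furan-2(5H)-one, via oxamagnesacycle 11 (not isolated), via magnesium hydroxy-carboxylate 12 (not isolated)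
Conditions: 10, CuI (15 mol%), Et2O/toluene, 0 → 35 °C; then CO2 (1 atm), −20 → 23 °C; then 1 M HCl, 0 °C
Reagents that add atoms: carbon dioxide, O=C=O
Why: The first equivalent of 10 turns 8 into its magnesium alkoxide, and copper-assisted delivery of a silylmethyl group to the alkyne carbon next to the carbinol (C3), with magnesium ending on the far carbon (C4) trans to the new C–C bond, gives the five-membered oxamagnesacycle 11 (hydroxyl-directed anti-carbomagnesiation). The C4–Mg bond then adds to carbon dioxide to give carboxylate 12 with the carboxyl group cis to the carbinol, and acidification closes the butenolide by 5-exo-trig acyl substitution of the C2 hydroxyl at the carboxyl carbon (O1–C5 bond). The closest known reactions are the CuI-catalysed anti additions of Grignard reagents, (trimethylsilyl)methylmagnesium chloride among them, to propargylic alcohols and the carbon dioxide trapping of the resulting magnesium chelates to butenolides. No stereocentre is created, and C2, which serves only as the alkoxide anchor, keeps its configuration. The step needs carbon at C3, metal at C4 and anti addition, all of which follow from the alkoxide chelate; the phenyldimethylsilyl group is chosen because it is inert to the neighbouring magnesium alkoxide, the acidic work-up and plain silica, and copper catalysis at or below 35 °C is meant to let addition outrun deprotonation of the ArCH2 group.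

Step 6
Reactants: 13 (S)-4-[(dimethylphenylsilyl)methyl]-3-(2,4,5-trimethoxybenzyl)-5-(3,4,5-trimethoxyphenyl)furan-2(5H)-one
Product: 14 (3R,4S,5R)-4-[(dimethylphenylsilyl)methyl]-3-(2,4,5-trimethoxybenzyl)-5-(3,4,5-trimethoxyphenyl)dihydrofuran-2(3H)-one
Conditions: H2 (4 atm), 5% Rh/Al2O3, EtOAc, 23 °C
Reagents that add atoms: none
Why: Heterogeneous syn hydrogenation of the tetrasubstituted butenolide alkene: the flat ring is adsorbed on the face opposite the aryl group at C2, so both hydrogens enter anti to it and C3 and C4 are set together, all-cis to the aryl group; rhodium on alumina is the catalyst least prone to cleave the benzylic lactone C–O bond (the change of the aryl-carbon descriptor from S to R is only a change in ranking).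

Step 7
Reactants: 14 (3R,4S,5R)-4-[(dimethylphenylsilyl)methyl]-3-(2,4,5-trimethoxybenzyl)-5-(3,4,5-trimethoxyphenyl)dihydrofuran-2(3H)-one
Product: 15 (3R,4S,5R)-4-[(dimethylphenylsilyl)methyl]-3-(2,4,5-trimethoxybenzyl)-5-(3,4,5-trimethoxyphenyl)tetrahydrofuran-2-ol (anomer mixture)
Conditions: i-Bu2AlH (1.2 equiv), CH2Cl2, −78 °C; aq. potassium sodium tartrate
Reagents that add atoms: none
Why: Partial reduction of a γ-lactone to the lactol by i-Bu2AlH at −78 °C, where the aluminium hemiacetal persists until work-up; the silane and the three stereocentres are untouched.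

Step 8
Reactants: 15 (3R,4S,5R)-4-[(dimethylphenylsilyl)methyl]-3-(2,4,5-trimethoxybenzyl)-5-(3,4,5-trimethoxyphenyl)tetrahydrofuran-2-ol
Product: 16 {[(2R,3S,4R)-4-(2,4,5-trimethoxybenzyl)-2-(3,4,5-trimethoxyphenyl)tetrahydrofuran-3-yl]methyl}dimethyl(phenyl)silane
Conditions: Et3SiH, BF3·OEt2, CH2Cl2, −78 °C; NaHCO3 quench at −78 °C
Reagents that add atoms: none
Why: Ionic hydrogenation of the lactol (BF3-promoted oxocarbenium formation, then hydride transfer from Et3SiH), kept at −78 °C so that the C2 benzylic ether is not ionised; C5 becomes CH2, so no stereocentre is involved.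

Step 9
Reactants: 16 {[(2R,3S,4R)-4-(2,4,5-trimethoxybenzyl)-2-(3,4,5-trimethoxyphenyl)tetrahydrofuran-3-yl]methyl}dimethyl(phenyl)silane
Product: 17 [(2R,3R,4R)-4-(2,4,5-trimethoxybenzyl)-2-(3,4,5-trimethoxyphenyl)tetrahydrofuran-3-yl]methanol
Conditions: KH, t-BuOOH, N-methylpyrrolidone, 0 → 23 °C; then (n-Bu)4NF, 70 °C
Reagents that add atoms: tert-butyl hydroperoxide, CC(C)(C)OO
Why: Fleming–Tamao oxidation in its nucleophilic form: tert-butylperoxide adds to silicon, the phenyl group shifts from silicon to oxygen first, and fluoride-assisted peroxide rearrangement of the CH2–Si bond then gives the alcohol, with no mercury salt, bromine or strong acid present to attack the two trimethoxyarenes or the benzylic ether (C3 changes from S to R in name only).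

Compound list
1 | 1-bromo-2,4,5-trimethoxybenzene | COc1cc(OC)c(OC)cc1Br | starting material
2 | 3-bromo-1-(trimethylsilyl)prop-1-yne | C[Si](C)(C)C#CCBr | starting material
3 | (2,4,5-trimethoxyphenyl)magnesium bromide | COc1cc(OC)c(OC)cc1[Mg]Br | intermediate
4 | trimethyl[3-(2,4,5-trimethoxyphenyl)prop-1-yn-1-yl]silane | COc1cc(OC)c(OC)cc1CC#C[Si](C)(C)C | intermediate
5 | 1,2,4-trimethoxy-5-(prop-2-yn-1-yl)benzene | COc1cc(OC)c(OC)cc1CC#C | intermediate
6 | 3,4,5-trimethoxybenzaldehyde | COc1cc(C=O)cc(OC)c1OC | starting material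
7 | ethyl[3-(2,4,5-trimethoxyphenyl)prop-1-yn-1-yl]zinc | CC[Zn]C#CCc1cc(OC)c(OC)cc1OC | intermediate
8 | (S)-1-(3,4,5-trimethoxyphenyl)-4-(2,4,5-trimethoxyphenyl)but-2-yn-1-ol | O[C@@H](c1cc(OC)c(OC)c(OC)c1)C#CCc1cc(OC)c(OC)cc1OC | intermediate
9 | (chloromethyl)dimethyl(phenyl)silane | C[Si](C)(CCl)c1ccccc1 | starting material
10 | [(dimethylphenylsilyl)methyl]magnesium chloride | C[Si](C)(C[Mg]Cl)c1ccccc1 | intermediate
11 | (5S)-4-[(dimethylphenylsilyl)methyl]-3-(2,4,5-trimethoxybenzyl)-5-(3,4,5-trimethoxyphenyl)-2,5-dihydro-1,2-oxamagnesole (ether-solvated chelate) | O1[C@@H](c2cc(OC)c(OC)c(OC)c2)C(C[Si](C)(C)c2ccccc2)=C([Mg]1)Cc1cc(OC)c(OC)cc1OC | intermediate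
12 | (2E,4S)-3-[(dimethylphenylsilyl)methyl]-4-hydroxy-2-(2,4,5-trimethoxybenzyl)-4-(3,4,5-trimethoxyphenyl)but-2-enoic acid, present as its magnesium salt (drawn as the free acid) | O[C@@H](c1cc(OC)c(OC)c(OC)c1)/C(C[Si](C)(C)c1ccccc1)=C(\C(O)=O)Cc1cc(OC)c(OC)cc1OC | intermediate
13 | (S)-4-[(dimethylphenylsilyl)methyl]-3-(2,4,5-trimethoxybenzyl)-5-(3,4,5-trimethoxyphenyl)furan-2(5H)-one | O=C1O[C@@H](c2cc(OC)c(OC)c(OC)c2)C(C[Si](C)(C)c2ccccc2)=C1Cc1cc(OC)c(OC)cc1OC | intermediate
14 | (3R,4S,5R)-4-[(dimethylphenylsilyl)methyl]-3-(2,4,5-trimethoxybenzyl)-5-(3,4,5-trimethoxyphenyl)dihydrofuran-2(3H)-one (all-cis) | COc1cc(OC)c(OC)cc1C[C@H]1C(=O)O[C@@H](c2cc(OC)c(OC)c(OC)c2)[C@H]1C[Si](C)(C)c1ccccc1 | intermediate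
15 | (3R,4S,5R)-4-[(dimethylphenylsilyl)methyl]-3-(2,4,5-trimethoxybenzyl)-5-(3,4,5-trimethoxyphenyl)tetrahydrofuran-2-ol (anomer mixture) | COc1cc(OC)c(OC)cc1C[C@H]1C(O)O[C@@H](c2cc(OC)c(OC)c(OC)c2)[C@H]1C[Si](C)(C)c1ccccc1 | intermediate
16 | {[(2R,3S,4R)-4-(2,4,5-trimethoxybenzyl)-2-(3,4,5-trimethoxyphenyl)tetrahydrofuran-3-yl]methyl}dimethyl(phenyl)silane | COc1cc(OC)c(OC)cc1C[C@H]1CO[C@@H](c2cc(OC)c(OC)c(OC)c2)[C@H]1C[Si](C)(C)c1ccccc1 | intermediate
17 | [(2R,3R,4R)-4-(2,4,5-trimethoxybenzyl)-2-(3,4,5-trimethoxyphenyl)tetrahydrofuran-3-yl]methanol | COc1cc(OC)c(OC)cc1C[C@H]1CO[C@@H](c2cc(OC)c(OC)c(OC)c2)[C@H]1CO | target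

Total step count: 9 (the preparation of Grignard reagent 10 counted as step 4).
Longest linear sequence: 8 steps (1, 2, 3, 5, 6, 7, 8, 9) from 1.

Steps most likely to fail

Step 5. The hindered, chelated alkenylmagnesium 11 may take up carbon dioxide too slowly and be protonated instead, so that ring closure in the same flask gives little lactone. The fallback separates C–C bond formation from carbonylation. Setting out from 8, the same CuI-catalysed addition of 10 is quenched with I2 instead of CO2, which should give (1S,2E)-2-[(dimethylphenylsilyl)methyl]-3-iodo-1-(3,4,5-trimethoxyphenyl)-4-(2,4,5-trimethoxyphenyl)but-2-en-1-ol F1. Palladium-catalysed carbonylative lactonisation of the cis iodo alcohol (CO 1 atm, PdCl2(PPh3)2, NaHCO3, THF, 50 °C) then closes the butenolide and returns to 13.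

Step 6. Hydrogen uptake at the crowded tetrasubstituted alkene may be slow. Under forcing conditions, hydrogenolysis of the allylic and benzylic C–O bond, saturation of the phenyl ring on silicon, or incomplete face selectivity may take over. The fallback replaces surface hydrogenation by a hydride conjugate reduction. Setting out from 13 (NaBH4, NiCl2·6H2O, MeOH/THF, −20 °C), hydride should enter at C3 anti to the C2 aryl group. The enolate is then protonated kinetically at C4 from the same open face, which again gives the all-cis lactone and returns to 14. This fallback makes no new compound (F0).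

Step 8. BF3 may ionise the C2 benzylic C–O bond as well as the lactol. That would epimerise C2 to the 2,3-trans ether or let the 2,4,5-trimethoxyphenyl ring attack C2. The fallback avoids any Lewis acid and closes the ether by alkylation. Setting out from 14, LiAlH4 (THF, 0 °C) should give (1R,2S,3R)-2-[(dimethylphenylsilyl)methyl]-3-(2,4,5-trimethoxybenzyl)-1-(3,4,5-trimethoxyphenyl)butane-1,4-diol F2. Selective sulfonylation of the primary hydroxyl (TsCl, pyridine, 0 °C) gives (2R,3S,4R)-4-hydroxy-3-[(dimethylphenylsilyl)methyl]-2-(2,4,5-trimethoxybenzyl)-4-(3,4,5-trimethoxyphenyl)butyl 4-methylbenzenesulfonate F3. The benzylic alkoxide (NaH, THF, 0 °C) then displaces the sulfonate in a 5-exo-tet closure that leaves the C2–O bond intact and returns to 16.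

Further compounds
F1 | step 5 | (1S,2E)-2-[(dimethylphenylsilyl)methyl]-3-iodo-1-(3,4,5-trimethoxyphenyl)-4-(2,4,5-trimethoxyphenyl)but-2-en-1-ol | O[C@@H](c1cc(OC)c(OC)c(OC)c1)/C(C[Si](C)(C)c1ccccc1)=C(\I)Cc1cc(OC)c(OC)cc1OC
F0 | step 6 | none | none
F2 | step 8 | (1R,2S,3R)-2-[(dimethylphenylsilyl)methyl]-3-(2,4,5-trimethoxybenzyl)-1-(3,4,5-trimethoxyphenyl)butane-1,4-diol | COc1cc(OC)c(OC)cc1C[C@@H](CO)[C@H](C[Si](C)(C)c1ccccc1)[C@@H](O)c1cc(OC)c(OC)c(OC)c1
F3 | step 8 | (2R,3S,4R)-4-hydroxy-3-[(dimethylphenylsilyl)methyl]-2-(2,4,5-trimethoxybenzyl)-4-(3,4,5-trimethoxyphenyl)butyl 4-methylbenzenesulfonate | COc1cc(OC)c(OC)cc1C[C@@H](COS(=O)(=O)c1ccc(C)cc1)[C@H](C[Si](C)(C)c1ccccc1)[C@@H](O)c1cc(OC)c(OC)c(OC)c1
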